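**Strategy.** Ring B (C1'–C6', the trimethylcyclohexane) is disconnected at C1'–C2'. The plan exploits that C1' is the exocyclic γ-carbon of the ring A enone (O=C1–C2=C3–C1'). Its hydrogen is acidic, so a precursor that is a mixture of C1' epimers and carries a tethered 2-(acyloxymethyl)allyl unit can be funnelled through the planar dienolate into one quaternary configuration. A ligand-controlled palladium-catalysed allylic alkylation does this and closes ring B in the same operation. The methylidene left at C3' is then hydromethylated to the gem-dimethyl group. The side-chain centre comes from a chirality-transferring Claisen rearrangement, the ring A centre from a catalytic hydroxymethylation.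

Key step: step 8

Atom labels: ring A = cyclohex-2-en-1-one, C1 (C=O), C2 (bears the propanoic acid carbon), C3 (bears ring B), C4, C5, C6 (bears CH2OCHO). Ring B = C1' (quaternary, methyl), C2' (CH2 between C1' and C3'), C3' (CMe2), C4', C5', C6'.

Assumption: (2R,3E)-pent-3-en-2-ol is bought as the single enantiomer; lipase resolution of the cheap racemate is the alternative source.

Step 1
Reactants: 1 3-chlorocyclohex-2-en-1-one; 2 (2R,3E)-pent-3-en-2-ol
Product: 3 3-{[(2R,3E)-pent-3-en-2-yl]oxy}cyclohex-2-en-1-one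
Conditions: NaH, THF, 0 to 23 °C
Reagents that add atoms: none
Why: Addition–elimination (vinylogous acyl substitution) of the sodium alkoxide on the β-chloroenone forms the enol ether without touching the carbinol C–O bond, so the (R) configuration is retained.

Step 2
Reactants: 3 3-{[(2R,3E)-pent-3-en-2-yl]oxy}cyclohex-2-en-1-one
Product: 4 2-[(2S,3E)-pent-3-en-2-yl]cyclohexane-1,3-dione
Conditions: o-xylene, 150 °C, sealed tube
Reagents that add atoms: none
Why: Claisen rearrangement; the allyl fragment reacts suprafacially with its carbinol methyl pseudo-equatorial, which should give the (E)-alkene and transfer the (R) carbinol configuration to the new (S) centre (the future acid α-carbon), while the ring carbon ends as the achiral C2 of the dione.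

Step 3
Reactants: 4 2-[(2S,3E)-pent-3-en-2-yl]cyclohexane-1,3-dione
Product: 5 3-methoxy-2-[(2S,3E)-pent-3-en-2-yl]cyclohex-2-en-1-one
Conditions: Me2SO4, K2CO3, acetone, reflux
Reagents that add atoms: dimethyl sulfate, COS(=O)(=O)OC
Why: O-alkylation of the enolised 2-substituted 1,3-dione (hard electrophile, hindered C2) gives the vinylogous ester needed for the Stork–Danheiser transposition; the dione is symmetric, so one product is expected.

Step 4
Reactants: 6 2-methylprop-2-en-1-ol; 7 1,3-dibromobutane
Product: 9 6-bromo-2-methylideneheptan-1-ol (racemic), via dilithio alkoxide 8 (not isolated)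
Conditions: n-BuLi (2.2 equiv), TMEDA, Et2O/hexane, 0 to 23 °C; then 7, −78 to 0 °C; H2O
Reagents that add atoms: none
Why: Double deprotonation gives the O,C-dianion, whose allylic carbanion should displace the primary bromide (SN2 C-alkylation) in preference to the secondary one.

Step 5
Reactants: 9 6-bromo-2-methylideneheptan-1-ol
Product: 10 [(6-bromo-2-methylideneheptyl)oxy](tert-butyl)dimethylsilane
Conditions: TBSCl, imidazole, CH2Cl2, 23 °C
Reagents that add atoms: tert-butyldimethylsilyl chloride, CC(C)(C)[Si](C)(C)Cl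
Why: Standard silylation of the primary alcohol protects it for the organometallic step.

Step 6
Reactants: 10 [(6-bromo-2-methylideneheptyl)oxy](tert-butyl)dimethylsilane; 5 3-methoxy-2-[(2S,3E)-pent-3-en-2-yl]cyclohex-2-en-1-one
Product: 13 3-(7-hydroxy-6-methylideneheptan-2-yl)-2-[(2S,3E)-pent-3-en-2-yl]cyclohex-2-en-1-one (both C1' epimers), via Grignard reagent 11 (not isolated), via silyl ether enone 12 (not isolated)
Conditions: Mg, THF, 23 °C; CeCl3, THF, −78 °C; 5, −78 to 0 °C; then 2 M HCl, THF, 23 °C
Reagents that add atoms: water, O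
Why: Stork–Danheiser transposition: the cerium-modified secondary Grignard reagent adds 1,2 to the vinylogous ester and aqueous acid unmasks the transposed enone and removes the silyl group; C1' forms as both epimers, which is harmless because step 8 erases it.

Step 7
Reactants: 13 3-(7-hydroxy-6-methylideneheptan-2-yl)-2-[(2S,3E)-pent-3-en-2-yl]cyclohex-2-en-1-one
Product: 14 tert-butyl 2-methylidene-6-{3-oxo-2-[(2S,3E)-pent-3-en-2-yl]cyclohex-1-en-1-yl}heptyl carbonate (both C1' epimers)
Conditions: Boc2O, DMAP (10 mol %), CH2Cl2, 0 to 23 °C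
Reagents that add atoms: di-tert-butyl dicarbonate, CC(C)(C)OC(=O)OC(=O)OC(C)(C)C
Why: Acylation of the primary allylic alcohol gives a carbonate that ionises with zerovalent palladium and liberates its own base (tert-butoxide).

Step 8
Reactants: 14 tert-butyl 2-methylidene-6-{3-oxo-2-[(2S,3E)-pent-3-en-2-yl]cyclohex-1-en-1-yl}heptyl carbonate (both C1' epimers)
Product: 15 3-[(1S)-1-methyl-3-methylidenecyclohexyl]-2-[(2S,3E)-pent-3-en-2-yl]cyclohex-2-en-1-one
Conditions: Pd2(dba)3·CHCl3 (2.5 mol %), trans-N,N'-bis[2-(diphenylphosphino)benzoyl]cyclohexane-1,2-diamine (7.5 mol %, using the enantiomer that gives 1S), THF (0.01 M), 25 to 40 °C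
Reagents that add atoms: none
Why: Proposed new method: the zerovalent palladium–diphosphine complex ionises the allylic carbonate, releasing CO2 and tert-butoxide, which reversibly deprotonates the enone; of the interconverting enolates only the exocyclic C3=C1' dienolate can reach a terminus of the 2-tethered π-allyl through a six-membered transition state, so C1' attacks C2' on the face opposite palladium. The closest known reaction types are the palladium-catalysed asymmetric allylic alkylation of prochiral ketone enolates to quaternary α-centres and Tsuji–Trost cycloalkylations. Ring B closes in a 6-endo sense on the π-allyl (formally 6-exo-tet at the C2'–O carbon of the carbonate), and since the two allyl termini are equivalent the electrophile poses no regiochemical question. C1' is planar in the dienolate, so both C1' epimers of 14 and both dienolate geometries converge, and the chiral ligand pocket is expected to select the face that gives (1S). The step needs γ-exocyclic attack over α, O, α' and endocyclic γ attack, which ring size secures (six against eight or ten members), and cyclisation over oligomerisation, which dilution secures.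

Step 9
Reactants: 15 3-[(1S)-1-methyl-3-methylidenecyclohexyl]-2-[(2S,3E)-pent-3-en-2-yl]cyclohex-2-en-1-one
Product: 17 2-[(2S,3E)-pent-3-en-2-yl]-3-[(1S)-1,3,3-trimethylcyclohexyl]cyclohex-2-en-1-one, via sulfonylhydrazide adduct 16 (not isolated)
Conditions: Fe(acac)3 (30 mol %), PhSiH3, CH2=NNHSO2(CH2)7CH3, THF/MeOH, 23 °C; then MeOH, 60 °C
Reagents that add atoms: formaldehyde octane-1-sulfonylhydrazone, C=NNS(=O)(=O)CCCCCCCC
Why: Iron-hydride hydrogen-atom transfer (olefin hydromethylation) puts H on the exocyclic CH2, the tertiary C3' radical adds to the hydrazone carbon and the adduct loses sulfinate and N2 on warming to leave the second methyl; the 1,1-disubstituted alkene should react far faster than the 1,2-disubstituted propenyl group or the electron-poor enone, and no stereocentre is formed.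

Step 10
Reactants: 17 2-[(2S,3E)-pent-3-en-2-yl]-3-[(1S)-1,3,3-trimethylcyclohexyl]cyclohex-2-en-1-one
Product: 18 trimethyl({6-[(2S,3E)-pent-3-en-2-yl]-5-[(1S)-1,3,3-trimethylcyclohexyl]cyclohexa-1,5-dien-1-yl}oxy)silane
Conditions: LDA, THF, −78 °C; TMSCl, Et3N, −78 to 0 °C
Reagents that add atoms: chlorotrimethylsilane, C[Si](C)(C)Cl
Why: Kinetic deprotonation of the enone at C6 (α') and O-silylation give the cross-conjugated silyl dienol ether; the doubly allylic side-chain C–H is far less acidic and should stay untouched.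

Step 11
Reactants: 18 trimethyl({6-[(2S,3E)-pent-3-en-2-yl]-5-[(1S)-1,3,3-trimethylcyclohexyl]cyclohexa-1,5-dien-1-yl}oxy)silane
Product: 19 (6S)-6-(hydroxymethyl)-2-[(2S,3E)-pent-3-en-2-yl]-3-[(1S)-1,3,3-trimethylcyclohexyl]cyclohex-2-en-1-one
Conditions: Sc(OTf)3 (10 mol %), C2-symmetric 6,6'-bis(1-hydroxy-2,2-dimethylpropyl)-2,2'-bipyridine (12 mol %, of the handedness that delivers 6S), 35% aq. HCHO, DME/H2O 9:1, −20 °C
Reagents that add atoms: formaldehyde, C=O
Why: Catalytic asymmetric Mukaiyama aldol (hydroxymethylation) in aqueous medium; the chiral scandium–bipyridine complex, not the remote resident centres, selects the enol ether face and should set (6S).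

Step 12
Reactants: 19 (6S)-6-(hydroxymethyl)-2-[(2S,3E)-pent-3-en-2-yl]-3-[(1S)-1,3,3-trimethylcyclohexyl]cyclohex-2-en-1-one
Product: 20 {(1S)-2-oxo-3-[(2S,3E)-pent-3-en-2-yl]-4-[(1S)-1,3,3-trimethylcyclohexyl]cyclohex-3-en-1-yl}methyl formate
Conditions: HCO2CH2CF3 (neat), 50 °C
Reagents that add atoms: 2,2,2-trifluoroethyl formate, O=COCC(F)(F)F
Why: Neutral formyl transfer (transesterification) to the primary alcohol avoids base, which would trigger β-elimination or epimerisation at C6.

Step 13
Reactants: 20 {(1S)-2-oxo-3-[(2S,3E)-pent-3-en-2-yl]-4-[(1S)-1,3,3-trimethylcyclohexyl]cyclohex-3-en-1-yl}methyl formate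
Product: 22 (2R)-2-{(5S)-5-[(formyloxy)methyl]-6-oxo-2-[(1S)-1,3,3-trimethylcyclohexyl]cyclohex-1-en-1-yl}propanoic acid, via aldehyde 21 (not isolated)
Conditions: O3, CH2Cl2, −78 °C; Me2S; then NaClO2, NaH2PO4, 2-methylbut-2-ene, t-BuOH/H2O, 0 °C
Reagents that add atoms: ozone, [O-][O+]=O; sodium chlorite, [Na+].[O-]Cl=O
Why: Ozonolysis should cleave only the electron-rich disubstituted alkene, and immediate cold Pinnick oxidation of the labile α-branched aldehyde gives the acid with the side-chain centre intact (its descriptor changes from S to R only because CO2H outranks the ring carbon).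

**Compound list**

1 | 3-chlorocyclohex-2-en-1-one | O=C1CCCC(Cl)=C1 | starting material
2 | (2R,3E)-pent-3-en-2-ol | C/C=C/[C@@H](C)O | starting material
3 | 3-{[(2R,3E)-pent-3-en-2-yl]oxy}cyclohex-2-en-1-one | C/C=C/[C@@H](C)OC1=CC(=O)CCC1 | intermediate
4 | 2-[(2S,3E)-pent-3-en-2-yl]cyclohexane-1,3-dione | C[C@@H](/C=C/C)C1C(=O)CCCC1=O | intermediate
5 | 3-methoxy-2-[(2S,3E)-pent-3-en-2-yl]cyclohex-2-en-1-one | C[C@@H](/C=C/C)C1=C(OC)CCCC1=O | intermediate
6 | 2-methylprop-2-en-1-ol | CC(=C)CO | starting material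
7 | 1,3-dibromobutane | CC(Br)CCBr | starting material
8 | dilithio derivative of 6 (lithium 2-(lithiomethyl)prop-2-en-1-olate) | [Li]CC(=C)CO[Li] | intermediate
9 | 6-bromo-2-methylideneheptan-1-ol | CC(Br)CCCC(=C)CO | intermediate
10 | [(6-bromo-2-methylideneheptyl)oxy](tert-butyl)dimethylsilane | CC(Br)CCCC(=C)CO[Si](C)(C)C(C)(C)C | intermediate
11 | {7-[(tert-butyldimethylsilyl)oxy]-6-methylideneheptan-2-yl}magnesium bromide | CC([Mg]Br)CCCC(=C)CO[Si](C)(C)C(C)(C)C | intermediate
12 | 3-{7-[(tert-butyldimethylsilyl)oxy]-6-methylideneheptan-2-yl}-2-[(2S,3E)-pent-3-en-2-yl]cyclohex-2-en-1-one | C[C@@H](/C=C/C)C1=C(C(C)CCCC(=C)CO[Si](C)(C)C(C)(C)C)CCCC1=O | intermediate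
13 | 3-(7-hydroxy-6-methylideneheptan-2-yl)-2-[(2S,3E)-pent-3-en-2-yl]cyclohex-2-en-1-one | C[C@@H](/C=C/C)C1=C(C(C)CCCC(=C)CO)CCCC1=O | intermediate
14 | tert-butyl 2-methylidene-6-{3-oxo-2-[(2S,3E)-pent-3-en-2-yl]cyclohex-1-en-1-yl}heptyl carbonate | C[C@@H](/C=C/C)C1=C(C(C)CCCC(=C)COC(=O)OC(C)(C)C)CCCC1=O | intermediate
15 | 3-[(1S)-1-methyl-3-methylidenecyclohexyl]-2-[(2S,3E)-pent-3-en-2-yl]cyclohex-2-en-1-one | C[C@@H](/C=C/C)C1=C([C@@]2(C)CCCC(=C)C2)CCCC1=O | intermediate
16 | N'-({1,3-dimethyl-3-[3-oxo-2-((2S,3E)-pent-3-en-2-yl)cyclohex-1-en-1-yl]cyclohexyl}methyl)octane-1-sulfonohydrazide | C[C@@H](/C=C/C)C1=C([C@@]2(C)CCCC(C)(CNNS(=O)(=O)CCCCCCCC)C2)CCCC1=O | intermediate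
17 | 2-[(2S,3E)-pent-3-en-2-yl]-3-[(1S)-1,3,3-trimethylcyclohexyl]cyclohex-2-en-1-one | C[C@@H](/C=C/C)C1=C([C@@]2(C)CCCC(C)(C)C2)CCCC1=O | intermediate
18 | trimethyl({6-[(2S,3E)-pent-3-en-2-yl]-5-[(1S)-1,3,3-trimethylcyclohexyl]cyclohexa-1,5-dien-1-yl}oxy)silane | C[C@@H](/C=C/C)C1=C([C@@]2(C)CCCC(C)(C)C2)CCC=C1O[Si](C)(C)C | intermediate
19 | (6S)-6-(hydroxymethyl)-2-[(2S,3E)-pent-3-en-2-yl]-3-[(1S)-1,3,3-trimethylcyclohexyl]cyclohex-2-en-1-one | C[C@@H](/C=C/C)C1=C([C@@]2(C)CCCC(C)(C)C2)CC[C@@H](CO)C1=O | intermediate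
20 | {(1S)-2-oxo-3-[(2S,3E)-pent-3-en-2-yl]-4-[(1S)-1,3,3-trimethylcyclohexyl]cyclohex-3-en-1-yl}methyl formate | C[C@@H](/C=C/C)C1=C([C@@]2(C)CCCC(C)(C)C2)CC[C@@H](COC=O)C1=O | intermediate
21 | {(1S)-2-oxo-3-[(2R)-1-oxopropan-2-yl]-4-[(1S)-1,3,3-trimethylcyclohexyl]cyclohex-3-en-1-yl}methyl formate | C[C@@H](C=O)C1=C([C@@]2(C)CCCC(C)(C)C2)CC[C@@H](COC=O)C1=O | intermediate
22 | (2R)-2-{(5S)-5-[(formyloxy)methyl]-6-oxo-2-[(1S)-1,3,3-trimethylcyclohexyl]cyclohex-1-en-1-yl}propanoic acid | C[C@@H](C(=O)O)C1=C([C@@]2(C)CCCC(C)(C)C2)CC[C@@H](COC=O)C1=O | target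

**Totals.** 13 steps in all; the longest linear sequence is 11 steps (steps 1, 2, 3, 6 to 13).

**Steps most likely to fail**

Step 8 (Proposed new method). The risks are weak enantiofacial discrimination at the dienolate carbon, and slow γ-deprotonation that lets the π-allyl decay by proton loss to a 1,3-diene or by intermolecular allylation. The fallback uses known chemistry, sets out from 13 and comes back at 15. Alcohol 13 is converted (MsCl, Et3N; then LiCl, DMF) into the allylic chloride 3-(7-chloro-6-methylideneheptan-2-yl)-2-[(2S,3E)-pent-3-en-2-yl]cyclohex-2-en-1-one F1. KOt-Bu in t-BuOH/THF at high dilution then effects a classical base-mediated cycloalkylation of the equilibrating dienolate on the allylic halide. This should give 15 together with its C1' epimer 3-[(1R)-1-methyl-3-methylidenecyclohexyl]-2-[(2S,3E)-pent-3-en-2-yl]cyclohex-2-en-1-one F2. The two are diastereomers because of the resident (S) side-chain centre and are separated by preparative chromatography; 15 rejoins the route.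

Step 6. The risks are enolisation at C6 or β-hydride reduction in place of 1,2-addition at the hindered carbonyl, and radical cyclisation of the secondary hexenyl-type radical during magnesium insertion. The fallback sets out from 4 and 10 and comes back at 12. Dione 4 is converted (Tf2O, 2,6-lutidine, CH2Cl2, −78 °C) into 3-oxo-2-[(2S,3E)-pent-3-en-2-yl]cyclohex-1-en-1-yl trifluoromethanesulfonate F3. Bromide 10 is converted with zinc dust and LiCl in THF into {7-[(tert-butyldimethylsilyl)oxy]-6-methylideneheptan-2-yl}zinc bromide F4. Negishi coupling of the two (Pd(OAc)2, 2-dicyclohexylphosphino-2',6'-bis(dimethylamino)biphenyl, THF) gives 12, which is isolated here and desilylated with the same aqueous HCl to 13.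

Step 11. The risks are low facial selectivity on the hindered cross-conjugated enol ether, protodesilylation, and retro-aldol loss or β-elimination of the hydroxymethyl group. The fallback sets out from 17 and comes back at 19. Ketone 17 is condensed with (S)-1-amino-2-(methoxymethyl)pyrrolidine to the SAMP hydrazone of 17 F5. LDA followed by benzyl chloromethyl ether alkylates the aza-enolate at C6 under auxiliary control (SAMP-hydrazone alkylation) to give the SAMP hydrazone of F7 F6. Two-phase aqueous oxalic acid releases (6S)-6-[(benzyloxy)methyl]-2-[(2S,3E)-pent-3-en-2-yl]-3-[(1S)-1,3,3-trimethylcyclohexyl]cyclohex-2-en-1-one F7. BCl3·SMe2 at −78 °C removes the benzyl group without touching the alkenes and gives 19.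

**Further compounds**

F1 | step 8 | 3-(7-chloro-6-methylideneheptan-2-yl)-2-[(2S,3E)-pent-3-en-2-yl]cyclohex-2-en-1-one | C[C@@H](/C=C/C)C1=C(C(C)CCCC(=C)CCl)CCCC1=O
F2 | step 8 | 3-[(1R)-1-methyl-3-methylidenecyclohexyl]-2-[(2S,3E)-pent-3-en-2-yl]cyclohex-2-en-1-one | C[C@@H](/C=C/C)C1=C([C@]2(C)CCCC(=C)C2)CCCC1=O
F3 | step 6 | 3-oxo-2-[(2S,3E)-pent-3-en-2-yl]cyclohex-1-en-1-yl trifluoromethanesulfonate | C[C@@H](/C=C/C)C1=C(OS(=O)(=O)C(F)(F)F)CCCC1=O
F4 | step 6 | {7-[(tert-butyldimethylsilyl)oxy]-6-methylideneheptan-2-yl}zinc bromide | CC([Zn]Br)CCCC(=C)CO[Si](C)(C)C(C)(C)C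
F5 | step 11 | SAMP hydrazone of 17 | C[C@@H](/C=C/C)C1=C([C@@]2(C)CCCC(C)(C)C2)CCCC1=NN1CCC[C@H]1COC
F6 | step 11 | SAMP hydrazone of F7 | C[C@@H](/C=C/C)C1=C([C@@]2(C)CCCC(C)(C)C2)CC[C@@H](COCc2ccccc2)C1=NN1CCC[C@H]1COC
F7 | step 11 | (6S)-6-[(benzyloxy)methyl]-2-[(2S,3E)-pent-3-en-2-yl]-3-[(1S)-1,3,3-trimethylcyclohexyl]cyclohex-2-en-1-one | C[C@@H](/C=C/C)C1=C([C@@]2(C)CCCC(C)(C)C2)CC[C@@H](COCc2ccccc2)C1=O
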